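**Plan**

1. Retrosynthesis: first the late adjustments (C2 carbinol, C12 acetate, C5 ether, C1 methylene, C10–CH3), then C4–C5 and C6–C7 together, then C10–C6 and C2–C3 (two alkenyl additions to one cyclohexenone), then C3=C4 and C11–C12 in the side chain.
2. Enabling feature: C2 and C10 both carry oxygen and are linked around the ten-membered perimeter of the bicyclo[5.3.0]decane by C3–C4–C5–C6 and through the ring fusion by C1–C7–C6. With both as carbonyls, C4–C5 is the σ-bond of an oxy-Cope rearrangement of a 1,2-dialkenylcyclohex-3-ene-1,2-diol and C6–C7 is a transannular Michael bond.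
3. Forward: the six-membered ring 14 takes on both alkenyl arms (22), expands to a ten-membered ring (C4–C5), and closes across it to the five- and seven-membered rings (C6–C7) in the same flask; the cyclopentenone, the C10 carbinol, the C1 methylene and the C2 carbinol follow.
4. Stereochemistry: C11/C12 from an Evans aldol; the C8 silyloxy centre of 14 (later eliminated) sets C2 and C10 of 22; a chair oxy-Cope transfers these to C4/C5; C7 by attack anti to C8–O; C6 by equilibration; C10 by organocerium addition; C2 by CBS reduction.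

Key step: step 13

Remark: route numbering is C1 (=CH2 carbon) to C7 for the seven-membered ring, C6–C7–C8–C9–C10 for the five-membered ring, C11 (CH3-bearing) and C12 (O-bearing) in the side chain; TBS = tert-butyldimethylsilyl, TES = triethylsilyl, PMB = 4-methoxybenzyl; enone 14 and imide 3 are assumed to be catalogue compounds.

**Route**

Step 1
Reactants: 1 4-methylpent-3-en-1-ol
Product: 2 4-methylpent-3-enal
Conditions: Dess–Martin periodinane, NaHCO3, CH2Cl2, 0 °C; used crude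
Reagents that add atoms: none
Why: Dess–Martin oxidation under buffered, neutral conditions should give the β,γ-unsaturated aldehyde without migration of the double bond.

Step 2
Reactants: 3 (R)-4-benzyl-3-propanoyl-1,3-oxazolidin-2-one; 2 4-methylpent-3-enal
Product: 5 (R)-4-benzyl-3-[(2R,3S)-3-hydroxy-2,6-dimethylhept-5-enoyl]-1,3-oxazolidin-2-one, via dibutylboron Z-enolate 4 (not isolated)
Conditions: Bu2BOTf, Et3N, CH2Cl2, −78 to 0 °C; then 2, −78 to 0 °C; H2O2, pH 7 buffer, MeOH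
Reagents that add atoms: none
Why: Evans syn-aldol reaction; the Z-boron enolate reacts through a chair transition state on the face left open by the benzyl group, which should set C11 and C12 (2R,3S in this compound).

Step 3
Reactants: 5 (R)-4-benzyl-3-[(2R,3S)-3-hydroxy-2,6-dimethylhept-5-enoyl]-1,3-oxazolidin-2-one
Product: 6 (R)-4-benzyl-3-[(2R,3S)-3-(TBS-oxy)-2,6-dimethylhept-5-enoyl]-1,3-oxazolidin-2-one
Conditions: TBSOTf, 2,6-lutidine, CH2Cl2, −78 to 0 °C
Reagents that add atoms: tert-butyldimethylsilyl triflate CC(C)(C)[Si](C)(C)OS(=O)(=O)C(F)(F)F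
Why: standard silylation of a secondary aldol hydroxyl, which also blocks retro-aldol cleavage in the next step.

Step 4
Reactants: 6 (R)-4-benzyl-3-[(2R,3S)-3-(TBS-oxy)-2,6-dimethylhept-5-enoyl]-1,3-oxazolidin-2-one
Product: 7 (2S,3S)-3-(TBS-oxy)-2,6-dimethylhept-5-en-1-ol
Conditions: LiBH4, MeOH (1 equiv), THF, 0 °C
Reagents that add atoms: none
Why: reductive cleavage of the N-acyl oxazolidinone by LiBH4 should release the primary alcohol and the auxiliary without touching the silyl ether or the alkene.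

Step 5
Reactants: 7 (2S,3S)-3-(TBS-oxy)-2,6-dimethylhept-5-en-1-ol
Product: 8 (2R,3S)-3-(TBS-oxy)-2,6-dimethylhept-5-enal
Conditions: Dess–Martin periodinane, NaHCO3, CH2Cl2, 0 °C; used at once
Reagents that add atoms: none
Why: Dess–Martin oxidation is neutral and should not epimerise the α-stereocentre.

Step 6
Reactants: 8 (2R,3S)-3-(TBS-oxy)-2,6-dimethylhept-5-enal
Product: 9 (1E,3S,4S)-4-(TBS-oxy)-1-iodo-3,7-dimethylocta-1,6-diene
Conditions: CrCl2, CHI3, THF/dioxane, 0 °C to rt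
Reagents that add atoms: iodoform IC(I)I
Why: Takai olefination; the geminal dichromium species adds to the aldehyde and eliminates anti, which should give the E-iodoalkene (C3=C4).

Step 7
Reactants: 10 4-methoxybenzyl alcohol
Product: 11 4-methoxybenzyl vinyl ether
Conditions: vinyl acetate, [Ir(cod)Cl]2 (1 mol %), Na2CO3, toluene, 100 °C
Reagents that add atoms: vinyl acetate CC(=O)OC=C
Why: iridium-catalysed transfer vinylation of an alcohol by vinyl acetate is an established route to alkyl vinyl ethers.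

Step 8
Reactants: 11 4-methoxybenzyl vinyl ether
Product: 13 (Z)-2-bromoethenyl 4-methoxybenzyl ether, via 1,2-dibromoethyl ether 12 (not isolated)
Conditions: Br2, CH2Cl2, −78 °C; then Et3N, 0 °C to rt
Reagents that add atoms: bromine BrBr
Why: bromine addition to the enol ether and amine-induced loss of HBr from the α-bromo ether is the standard route to 2-bromovinyl ethers and should favour the Z-isomer; any E-isomer is removed by chromatography.

Step 9
Reactants: 14 (S)-4-(TBS-oxy)cyclohex-2-en-1-one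
Product: 16 (4S,6S)-4-(TBS-oxy)-6-hydroxycyclohex-2-en-1-one, via lithium dienolate 15 (not isolated)
Conditions: LiN(SiMe3)2, THF, −78 °C; then 2-(phenylsulfonyl)-3-phenyloxaziridine, −78 °C; aq. NH4Cl
Reagents that add atoms: 2-(phenylsulfonyl)-3-phenyloxaziridine O=S(=O)(c1ccccc1)N1OC1c1ccccc1
Why: Davis oxidation of the kinetic cross-conjugated enolate; oxygen should be delivered to C10 anti to the pseudo-axial C8 silyloxy group (trans product).

Step 10
Reactants: 16 (4S,6S)-4-(TBS-oxy)-6-hydroxycyclohex-2-en-1-one; 9 (1E,3S,4S)-4-(TBS-oxy)-1-iodo-3,7-dimethylocta-1,6-diene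
Product: 19 (1S,2S,5S)-5-(TBS-oxy)-2-[(1E,3S,4S)-4-(TBS-oxy)-3,7-dimethylocta-1,6-dien-1-yl]cyclohex-3-ene-1,2-diol, via lithium alkoxide 17 (not isolated), via alkenyllithium 18 (not isolated)
Conditions: 16: LiN(SiMe3)2 (1.0 equiv), THF, −78 °C; 9: t-BuLi (2.0 equiv), Et2O, −78 °C; combine at −78 °C; aq. NH4Cl
Reagents that add atoms: none
Why: chelation-controlled 1,2-addition of an alkenyllithium to an α-alkoxido enone; axial attack on the lithium chelate, anti to the pseudo-axial C8 silyloxy group, should place the alkenyl arm cis to the C10 oxygen and set C2 (S), with the E-geometry retained.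

Step 11
Reactants: 19 (1S,2S,5S)-5-(TBS-oxy)-2-[(1E,3S,4S)-4-(TBS-oxy)-3,7-dimethylocta-1,6-dien-1-yl]cyclohex-3-ene-1,2-diol
Product: 20 (2S,5S)-5-(TBS-oxy)-2-hydroxy-2-[(1E,3S,4S)-4-(TBS-oxy)-3,7-dimethylocta-1,6-dien-1-yl]cyclohex-3-en-1-one
Conditions: Dess–Martin periodinane, NaHCO3, CH2Cl2, 0 °C
Reagents that add atoms: none
Why: only the secondary carbinol (C10) can be oxidised, and the buffered neutral conditions should spare the β-silyloxy ketone and the tertiary bis-allylic alcohol.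

Step 12
Reactants: 20 (2S,5S)-5-(TBS-oxy)-2-hydroxy-2-[(1E,3S,4S)-4-(TBS-oxy)-3,7-dimethylocta-1,6-dien-1-yl]cyclohex-3-en-1-one; 13 (Z)-2-bromoethenyl 4-methoxybenzyl ether
Product: 22 (1R,2S,5S)-5-(TBS-oxy)-2-[(1E,3S,4S)-4-(TBS-oxy)-3,7-dimethylocta-1,6-dien-1-yl]-1-[(Z)-2-(PMB-oxy)ethenyl]cyclohex-3-ene-1,2-diol, via (Z)-2-(PMB-oxy)ethenyllithium 21 (not isolated)
Conditions: 13 (2.6 equiv), t-BuLi (5.2 equiv), Et2O, −78 °C; then 20, THF, −78 °C; aq. NH4Cl/NH3 (pH 8)
Reagents that add atoms: none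
Why: addition of a configurationally stable Z-2-alkoxyvinyllithium to an α-alkoxido ketone; in the chelate the C2 alkenyl arm is axial and attack anti to it should give the trans-dialkenyl diol (C10 R).

Step 13
Reactants: 22 (1R,2S,5S)-5-(TBS-oxy)-2-[(1E,3S,4S)-4-(TBS-oxy)-3,7-dimethylocta-1,6-dien-1-yl]-1-[(Z)-2-(PMB-oxy)ethenyl]cyclohex-3-ene-1,2-diol
Product: 25 (4S,5R,6R,7S,8S)-bicyclo[5.3.0]dec-1-en-10-one carrying 2-OTES; 5-OPMB; 8-OTBS; 4-[(2S,3S)-3-(TBS-oxy)-6-methylhept-5-en-2-yl] (route numbering), via ten-membered potassium enolate 23 (not isolated), via bicyclic potassium enolate 24 (not isolated)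
Conditions: KN(SiMe3)2 (1.0 equiv), 18-crown-6, THF, −78 to −20 °C; then Et3SiCl, Et3N, −78 °C
Reagents that add atoms: chlorotriethylsilane CC[Si](Cl)(CC)CC
Why: Proposed new method: the mono-potassium alkoxide of 22 should undergo a chair [3,3] anionic oxy-Cope rearrangement (closest known type: ring expansion of 1,2-dialkenylcyclohexanols and 1,2-diols) that breaks C2–C10 and forms C4–C5, after which proton transfer from the C10 enol to C3 leaves a Z-enone at C2 and a C10 enolate that adds across the ring to C7 (closest known type: transannular Michael addition in medium rings), and the resulting C1=C2 enolate is silylated. The ten-membered ring arises by ring expansion of the six-membered ring, and the five-membered ring (and so the seven-membered ring) closes in a transannular 5-(enolendo)-exo-trig mode. C4 and C5 are fixed by the chair transition state (E-alkenyl arm equatorial, Z-alkoxyvinyl arm axial) with transfer of chirality from C2 and C10; C7 is fixed by attack anti to the C8 silyloxy group with H8 eclipsing the Z-enone (allylic strain); C6 is provisional and is corrected in step 14. The step needs the Michael addition to outrun transannular aldol addition and loss of the C5 ether from the C10 enolate, and needs the C1=C2 enolate to be trapped before it exchanges protons: aldol adducts should revert under the conditions, exactly one equivalent of base leaves no free base once the enone has formed, and the silylation is done at −78 °C.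

Step 14
Reactants: 25 the bicyclic TES enol ether of step 13
Product: 26 (4S,5R,6R,7S)-bicyclo[5.3.0]deca-1,8-dien-10-one carrying 2-OTES; 5-OPMB; 4-[(2S,3S)-3-(TBS-oxy)-6-methylhept-5-en-2-yl]
Conditions: DBU, CH2Cl2, 0 °C to rt
Reagents that add atoms: none
Why: E1cB loss of the C8 silyloxide from the C9 enolate should give the cyclopentenone, and the same base should equilibrate the α′-centre C6 to the trans ring fusion in which the C5–O, C6–C10 and C7–C8 bonds are mutually trans.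

Step 15
Reactants: 26 the cyclopentenone of step 14
Product: 27 (4S,5R,6R,7S,10S)-10-methylbicyclo[5.3.0]deca-1,8-dien-10-ol carrying 2-OTES; 5-OPMB; 4-[(2S,3S)-3-(TBS-oxy)-6-methylhept-5-en-2-yl]
Conditions: MeLi, CeCl3, THF, −78 °C; aq. NH4Cl
Reagents that add atoms: methyllithium [Li]C
Why: 1,2-addition of the non-basic organocerium reagent to the enone; attack anti to the pseudo-axial C6–H of the trans-fused system (torsional control) should place the hydroxyl cis to H6 (10S).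

Step 16
Reactants: 27 the tertiary alcohol of step 15
Product: 30 (4S,5R,6R,7R,10S)-10-hydroxy-10-methyl-1-methylidenebicyclo[5.3.0]dec-8-en-2-one carrying 5-OPMB; 4-[(2S,3S)-3-(TBS-oxy)-6-methylhept-5-en-2-yl], via Mannich base 28 (not isolated), via trimethylammonium iodide 29 (not isolated)
Conditions: CH2=NMe2+ Cl−, CH2Cl2, 0 °C to rt; then MeI, rt; then aq. NaHCO3
Reagents that add atoms: N,N-dimethylmethyleneiminium chloride C=[N+](C)C.[Cl-]
Why: Mannich reaction of the silyl enol ether places the aminomethyl group only on C1, and quaternisation followed by E1cB elimination should give the exocyclic enone.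

Step 17
Reactants: 30 the α-methylene ketone of step 16
Product: 31 (4S,5R,6R,7R,10S)-10-hydroxy-4-[(2S,3S)-3-hydroxy-6-methylhept-5-en-2-yl]-10-methyl-1-methylidene-5-(PMB-oxy)bicyclo[5.3.0]dec-8-en-2-one
Conditions: HF·pyridine, pyridine, THF, 0 °C
Reagents that add atoms: none
Why: buffered fluoride desilylation should remove the remaining TBS ether without ionising the tertiary allylic alcohol or adding to the enone.

Step 18
Reactants: 31 the C12 alcohol of step 17
Product: 32 (2S,3S)-2-[(4S,5R,6R,7R,10S)-10-hydroxy-10-methyl-1-methylidene-2-oxo-5-(PMB-oxy)bicyclo[5.3.0]dec-8-en-4-yl]-6-methylhept-5-en-3-yl acetate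
Conditions: Ac2O, pyridine, DMAP (cat.), CH2Cl2, 0 °C
Reagents that add atoms: acetic anhydride CC(=O)OC(C)=O
Why: the C12 hydroxyl is the only secondary alcohol present, and the tertiary C10 alcohol should not be acylated under these conditions.

Step 19
Reactants: 32 the acetate of step 18
Product: 33 (2S,3S)-2-[(4S,5R,6R,7R,10S)-5,10-dihydroxy-10-methyl-1-methylidene-2-oxobicyclo[5.3.0]dec-8-en-4-yl]-6-methylhept-5-en-3-yl acetate
Conditions: DDQ, CH2Cl2/pH 7 buffer, 0 °C
Reagents that add atoms: none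
Why: oxidative cleavage of the PMB ether by DDQ is compatible with the acetate, the alkenes and the enone, and is placed before the C2 reduction because DDQ can oxidise allylic alcohols.

Step 20
Reactants: 33 the enone diol of step 19
Product: 34 (2S,3S)-2-[(1S,3aR,5R,7S,8R,8aR)-1,5,8-trihydroxy-1-methyl-4-methylidene-1,3a,4,5,6,7,8,8a-octahydroazulen-7-yl]-6-methylhept-5-en-3-yl acetate (target; route descriptors 2R,4S,5R,6R,7R,10S,11S,12S)
Conditions: (S)-2-methyl-CBS-oxazaborolidine, catecholborane (excess), toluene, −78 to −40 °C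
Reagents that add atoms: none
Why: Corey–Bakshi–Shibata reduction gives 1,2-reduction under reagent control; with the alkenyl carbon C1 as the large group the (S)-catalyst should deliver hydride to give the (2R)-allylic alcohol.

**Compound list**

1 | 4-methylpent-3-en-1-ol | CC(C)=CCCO | starting material
2 | 4-methylpent-3-enal | CC(C)=CCC=O | intermediate
3 | (R)-4-benzyl-3-propanoyl-1,3-oxazolidin-2-one | CCC(=O)N1C(=O)OC[C@H]1Cc1ccccc1 | starting material
4 | dibutylboron Z-enolate of 3 | C/C=C(\OB(CCCC)CCCC)N1C(=O)OC[C@H]1Cc1ccccc1 | intermediate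
5 | (R)-4-benzyl-3-[(2R,3S)-3-hydroxy-2,6-dimethylhept-5-enoyl]-1,3-oxazolidin-2-one | O=C(N1C(=O)OC[C@H]1Cc1ccccc1)[C@H](C)[C@H](CC=C(C)C)O | intermediate
6 | (R)-4-benzyl-3-[(2R,3S)-3-(TBS-oxy)-2,6-dimethylhept-5-enoyl]-1,3-oxazolidin-2-one | O=C(N1C(=O)OC[C@H]1Cc1ccccc1)[C@H](C)[C@H](CC=C(C)C)O[Si](C)(C)C(C)(C)C | intermediate
7 | (2S,3S)-3-(TBS-oxy)-2,6-dimethylhept-5-en-1-ol | OC[C@H](C)[C@H](CC=C(C)C)O[Si](C)(C)C(C)(C)C | intermediate
8 | (2R,3S)-3-(TBS-oxy)-2,6-dimethylhept-5-enal | O=C[C@H](C)[C@H](CC=C(C)C)O[Si](C)(C)C(C)(C)C | intermediate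
9 | (1E,3S,4S)-4-(TBS-oxy)-1-iodo-3,7-dimethylocta-1,6-diene | I/C=C/[C@H](C)[C@H](CC=C(C)C)O[Si](C)(C)C(C)(C)C | intermediate
10 | 4-methoxybenzyl alcohol | COc1ccc(CO)cc1 | starting material
11 | 4-methoxybenzyl vinyl ether | C=COCc1ccc(OC)cc1 | intermediate
12 | 1,2-dibromoethyl 4-methoxybenzyl ether | BrCC(Br)OCc1ccc(OC)cc1 | intermediate
13 | (Z)-2-bromoethenyl 4-methoxybenzyl ether | Br/C=C\OCc1ccc(OC)cc1 | intermediate
14 | (S)-4-(TBS-oxy)cyclohex-2-en-1-one | O=C1C=C[C@@H](O[Si](C)(C)C(C)(C)C)CC1 | starting material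
15 | lithium dienolate of 14 | [Li+].[O-]C1=CC[C@H](O[Si](C)(C)C(C)(C)C)C=C1 | intermediate
16 | (4S,6S)-4-(TBS-oxy)-6-hydroxycyclohex-2-en-1-one | O=C1C=C[C@@H](O[Si](C)(C)C(C)(C)C)C[C@@H]1O | intermediate
17 | lithium alkoxide of 16 | O=C1C=C[C@@H](O[Si](C)(C)C(C)(C)C)C[C@@H]1[O-].[Li+] | intermediate
18 | (1E,3S,4S)-4-(TBS-oxy)-3,7-dimethylocta-1,6-dien-1-yllithium | [Li]/C=C/[C@H](C)[C@H](CC=C(C)C)O[Si](C)(C)C(C)(C)C | intermediate
19 | (1S,2S,5S)-5-(TBS-oxy)-2-[(1E,3S,4S)-4-(TBS-oxy)-3,7-dimethylocta-1,6-dien-1-yl]cyclohex-3-ene-1,2-diol | O[C@@]1(/C=C/[C@H](C)[C@H](CC=C(C)C)O[Si](C)(C)C(C)(C)C)C=C[C@@H](O[Si](C)(C)C(C)(C)C)C[C@@H]1O | intermediate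
20 | (2S,5S)-5-(TBS-oxy)-2-hydroxy-2-[(1E,3S,4S)-4-(TBS-oxy)-3,7-dimethylocta-1,6-dien-1-yl]cyclohex-3-en-1-one | O[C@@]1(/C=C/[C@H](C)[C@H](CC=C(C)C)O[Si](C)(C)C(C)(C)C)C=C[C@@H](O[Si](C)(C)C(C)(C)C)CC1=O | intermediate
21 | (Z)-2-(PMB-oxy)ethenyllithium | [Li]/C=C\OCc1ccc(OC)cc1 | intermediate
22 | (1R,2S,5S)-5-(TBS-oxy)-2-[(1E,3S,4S)-4-(TBS-oxy)-3,7-dimethylocta-1,6-dien-1-yl]-1-[(Z)-2-(PMB-oxy)ethenyl]cyclohex-3-ene-1,2-diol | O[C@@]1(/C=C/[C@H](C)[C@H](CC=C(C)C)O[Si](C)(C)C(C)(C)C)C=C[C@@H](O[Si](C)(C)C(C)(C)C)C[C@@]1(O)/C=C\OCc1ccc(OC)cc1 | intermediate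
23 | ten-membered potassium enolate (C2 ketone, Z-C1=C7, C6=C10 enolate, 5-OPMB, 8-OTBS, side chain on C4) | O=C1C[C@@H]([C@H](C)[C@H](CC=C(C)C)O[Si](C)(C)C(C)(C)C)[C@@H](OCc2ccc(OC)cc2)/C=C(\[O-])C[C@H](O[Si](C)(C)C(C)(C)C)/C=C\1.[K+] | intermediate
24 | bicyclic potassium enolate (C1=C2–OK, C10 ketone) | C1=C([O-])C[C@@H]([C@H](C)[C@H](CC=C(C)C)O[Si](C)(C)C(C)(C)C)[C@@H](OCc3ccc(OC)cc3)[C@H]2[C@H]1[C@@H](O[Si](C)(C)C(C)(C)C)CC2=O.[K+] | intermediate
25 | (4S,5R,6R,7S,8S)-bicyclo[5.3.0]dec-1-en-10-one with 2-OTES, 5-OPMB, 8-OTBS and 4-[(2S,3S)-3-(TBS-oxy)-6-methylhept-5-en-2-yl] | C1=C(O[Si](CC)(CC)CC)C[C@@H]([C@H](C)[C@H](CC=C(C)C)O[Si](C)(C)C(C)(C)C)[C@@H](OCc3ccc(OC)cc3)[C@H]2[C@H]1[C@@H](O[Si](C)(C)C(C)(C)C)CC2=O | intermediate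
26 | (4S,5R,6R,7S)-bicyclo[5.3.0]deca-1,8-dien-10-one with 2-OTES, 5-OPMB and the same C4 side chain | C1=C(O[Si](CC)(CC)CC)C[C@@H]([C@H](C)[C@H](CC=C(C)C)O[Si](C)(C)C(C)(C)C)[C@@H](OCc3ccc(OC)cc3)[C@H]2[C@H]1C=CC2=O | intermediate
27 | (4S,5R,6R,7S,10S)-10-methylbicyclo[5.3.0]deca-1,8-dien-10-ol with 2-OTES, 5-OPMB and the same C4 side chain | C1=C(O[Si](CC)(CC)CC)C[C@@H]([C@H](C)[C@H](CC=C(C)C)O[Si](C)(C)C(C)(C)C)[C@@H](OCc3ccc(OC)cc3)[C@H]2[C@H]1C=C[C@]2(C)O | intermediate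
28 | Mannich base: 1-(dimethylaminomethyl) C2 ketone (C1 epimers) | CN(C)CC1C(=O)C[C@@H]([C@H](C)[C@H](CC=C(C)C)O[Si](C)(C)C(C)(C)C)[C@@H](OCc3ccc(OC)cc3)[C@H]2[C@H]1C=C[C@]2(C)O | intermediate
29 | trimethylammonium iodide of 28 | C[N+](C)(C)CC1C(=O)C[C@@H]([C@H](C)[C@H](CC=C(C)C)O[Si](C)(C)C(C)(C)C)[C@@H](OCc3ccc(OC)cc3)[C@H]2[C@H]1C=C[C@]2(C)O.[I-] | intermediate
30 | (4S,5R,6R,7R,10S)-10-hydroxy-10-methyl-1-methylidenebicyclo[5.3.0]dec-8-en-2-one with 5-OPMB and 4-[(2S,3S)-3-(TBS-oxy)-6-methylhept-5-en-2-yl] | C=C1C(=O)C[C@@H]([C@H](C)[C@H](CC=C(C)C)O[Si](C)(C)C(C)(C)C)[C@@H](OCc3ccc(OC)cc3)[C@H]2[C@H]1C=C[C@]2(C)O | intermediate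
31 | (4S,5R,6R,7R,10S)-10-hydroxy-4-[(2S,3S)-3-hydroxy-6-methylhept-5-en-2-yl]-10-methyl-1-methylidene-5-(PMB-oxy)bicyclo[5.3.0]dec-8-en-2-one | C=C1C(=O)C[C@@H]([C@H](C)[C@H](CC=C(C)C)O)[C@@H](OCc3ccc(OC)cc3)[C@H]2[C@H]1C=C[C@]2(C)O | intermediate
32 | (2S,3S)-2-[(4S,5R,6R,7R,10S)-10-hydroxy-10-methyl-1-methylidene-2-oxo-5-(PMB-oxy)bicyclo[5.3.0]dec-8-en-4-yl]-6-methylhept-5-en-3-yl acetate | C=C1C(=O)C[C@@H]([C@H](C)[C@H](CC=C(C)C)OC(C)=O)[C@@H](OCc3ccc(OC)cc3)[C@H]2[C@H]1C=C[C@]2(C)O | intermediate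
33 | (2S,3S)-2-[(4S,5R,6R,7R,10S)-5,10-dihydroxy-10-methyl-1-methylidene-2-oxobicyclo[5.3.0]dec-8-en-4-yl]-6-methylhept-5-en-3-yl acetate | C=C1C(=O)C[C@@H]([C@H](C)[C@H](CC=C(C)C)OC(C)=O)[C@@H](O)[C@H]2[C@H]1C=C[C@]2(C)O | intermediate
34 | (2S,3S)-2-[(1S,3aR,5R,7S,8R,8aR)-1,5,8-trihydroxy-1-methyl-4-methylidene-1,3a,4,5,6,7,8,8a-octahydroazulen-7-yl]-6-methylhept-5-en-3-yl acetate | C=C1[C@H](O)C[C@@H]([C@H](C)[C@H](CC=C(C)C)OC(C)=O)[C@@H](O)[C@H]2[C@H]1C=C[C@]2(C)O | target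

**Step count and risks**

Total steps: 20. Longest linear sequence: 17 (steps 1–6, then 10–20).

Step 13 (key step). The cascade may stall at the ten-membered ring, lose the C5 ether by β-elimination from the C10 enolate, or scramble the C1=C2 enolate by proton exchange before silylation. Fallback, from 22 back to 25, with the events separated: excess KH with 18-crown-6 in THF runs only the anionic oxy-Cope rearrangement, as the dialkoxide, to the dipotassium bis-enolate F1, which cannot undergo Michael addition, and Et3SiCl gives the ten-membered bis(silyl enol ether) F2. Buffered hydrolysis (AcOH, wet THF, −20 °C) should cleave the more basic dienyl silyl ether first and give the ten-membered enone F3, which keeps the C10 TES enol ether. Catalytic Et3SiOTf in CH2Cl2 at −78 °C then effects a separate transannular Mukaiyama–Michael addition with silyl transfer, which returns to 25.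

Step 15. Methyl may add mainly to the face syn to H6 (anti to the C5 branch), giving the wrong C10 configuration. Fallback, from 26 back to 31, which delivers oxygen rather than carbon to C10: methyl addition as in step 15, without regard to face, gives the C10-epimeric carbinols F4, and methylenation as in step 16 gives enones F5. NaBH4/CeCl3·7H2O (alcohols F6) and TBSCl/imidazole mask the C2 enone as silyl ethers F7. Oxidative allylic transposition with [C5H5NH][CrO3Cl] converts both C10 epimers into the single enone F8 (C8 ketone, C9=C10–CH3). H2O2/NaOH epoxidation on the face anti to the C5 branch gives epoxy ketone F9, and Wharton transposition (N2H4·H2O, AcOH, MeOH) gives the C10 carbinol F10 with C8=C9 restored and the oxygen on the required face. HF·pyridine gives diol F11, and MnO2 reoxidises only the allylic C2 carbinol, which returns to 31.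

Step 10. The bulky alkenyllithium may add with poor facial selectivity or enolise the enone, giving the wrong C2 configuration and hence the wrong absolute sense at C4/C5. Fallback, from 8 back to 19, with a small linear nucleophile: Ohira–Bestmann homologation of 8 (dimethyl (1-diazo-2-oxopropyl)phosphonate, K2CO3, MeOH) gives alkyne F12. Its lithium acetylide F13 (n-BuLi) adds axially to the lithium alkoxide 17 to give the propargylic diol F14. Hydroxyl-directed trans-hydroalumination with NaAlH2(OCH2CH2OMe)2 in THF gives the E-alkene, which returns to 19.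

**Further compounds**

F1 | step 13 | dipotassium bis-enolate of the ten-membered ring | [O-]\C1=C/[C@@H]([C@H](C)[C@H](CC=C(C)C)O[Si](C)(C)C(C)(C)C)[C@@H](OCc2ccc(OC)cc2)/C=C(\[O-])C[C@H](O[Si](C)(C)C(C)(C)C)\C=C/1.[K+].[K+]
F2 | step 13 | ten-membered bis(triethylsilyl enol ether) | CC[Si](CC)(CC)O\C1=C/[C@@H]([C@H](C)[C@H](CC=C(C)C)O[Si](C)(C)C(C)(C)C)[C@@H](OCc2ccc(OC)cc2)/C=C(\O[Si](CC)(CC)CC)C[C@H](O[Si](C)(C)C(C)(C)C)\C=C/1
F3 | step 13 | ten-membered Z-enone with C10 triethylsilyl enol ether | O=C1C[C@@H]([C@H](C)[C@H](CC=C(C)C)O[Si](C)(C)C(C)(C)C)[C@@H](OCc2ccc(OC)cc2)/C=C(\O[Si](CC)(CC)CC)C[C@H](O[Si](C)(C)C(C)(C)C)/C=C\1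
F4 | step 15 | C10-epimeric mixture of carbinol 27 | C1=C(O[Si](CC)(CC)CC)C[C@@H]([C@H](C)[C@H](CC=C(C)C)O[Si](C)(C)C(C)(C)C)[C@@H](OCc3ccc(OC)cc3)[C@H]2[C@H]1C=CC2(C)O
F5 | step 15 | C10-epimeric mixture of enone 30 | C=C1C(=O)C[C@@H]([C@H](C)[C@H](CC=C(C)C)O[Si](C)(C)C(C)(C)C)[C@@H](OCc3ccc(OC)cc3)[C@H]2[C@H]1C=CC2(C)O
F6 | step 15 | C2 allylic alcohols from F5 (C2 and C10 epimers) | C=C1C(O)C[C@@H]([C@H](C)[C@H](CC=C(C)C)O[Si](C)(C)C(C)(C)C)[C@@H](OCc3ccc(OC)cc3)[C@H]2[C@H]1C=CC2(C)O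
F7 | step 15 | C2 TBS ethers of F6 | C=C1C(O[Si](C)(C)C(C)(C)C)C[C@@H]([C@H](C)[C@H](CC=C(C)C)O[Si](C)(C)C(C)(C)C)[C@@H](OCc3ccc(OC)cc3)[C@H]2[C@H]1C=CC2(C)O
F8 | step 15 | transposed enone (C8 ketone, C9=C10–CH3; C2 epimers) | C=C1C(O[Si](C)(C)C(C)(C)C)C[C@@H]([C@H](C)[C@H](CC=C(C)C)O[Si](C)(C)C(C)(C)C)[C@@H](OCc3ccc(OC)cc3)[C@H]2[C@H]1C(=O)C=C2C
F9 | step 15 | 9,10-epoxy C8 ketone (oxygen cis to H6) | C=C1C(O[Si](C)(C)C(C)(C)C)C[C@@H]([C@H](C)[C@H](CC=C(C)C)O[Si](C)(C)C(C)(C)C)[C@@H](OCc3ccc(OC)cc3)[C@H]2[C@H]1C(=O)[C@@H]4O[C@]24C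
F10 | step 15 | (10S)-carbinol with C8=C9, C2 OTBS | C=C1C(O[Si](C)(C)C(C)(C)C)C[C@@H]([C@H](C)[C@H](CC=C(C)C)O[Si](C)(C)C(C)(C)C)[C@@H](OCc3ccc(OC)cc3)[C@H]2[C@H]1C=C[C@]2(C)O
F11 | step 15 | C2,C12-diol from F10 | C=C1C(O)C[C@@H]([C@H](C)[C@H](CC=C(C)C)O)[C@@H](OCc3ccc(OC)cc3)[C@H]2[C@H]1C=C[C@]2(C)O
F12 | step 10 | (3S,4S)-4-(TBS-oxy)-3,7-dimethyloct-6-en-1-yne | C#C[C@H](C)[C@H](CC=C(C)C)O[Si](C)(C)C(C)(C)C
F13 | step 10 | lithium acetylide of F12 | [Li]C#C[C@H](C)[C@H](CC=C(C)C)O[Si](C)(C)C(C)(C)C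
F14 | step 10 | (1S,2R,5S)-5-(TBS-oxy)-2-[(3S,4S)-4-(TBS-oxy)-3,7-dimethyloct-6-en-1-yn-1-yl]cyclohex-3-ene-1,2-diol | O[C@@]1(C#C[C@H](C)[C@H](CC=C(C)C)O[Si](C)(C)C(C)(C)C)C=C[C@@H](O[Si](C)(C)C(C)(C)C)C[C@@H]1O
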